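**Plan**
- Retrosynthesis: first all benzyl ethers and a blocking bromine at C8 of the lower unit are removed; then the upper pyran ring is cut at O1–C2 and C3–C4 (retro-hetero-Diels–Alder) into an ortho-quinone methide and a (Z)-enol gallate; then the carbinol C4–C4a bond is cut into a lower-unit 6-carbaldehyde and 3,5-bis(benzyloxy)phenol.
- Forward: the bought lower flavan, (−)-epicatechin, is benzylated, brominated at C8, galloylated and formylated at C6; the upper A ring is attached by ortho-hydroxyalkylation; the upper pyran ring is closed last by a dehydrative [4+2] cycloaddition that also brings in ring B and the second gallate; one hydrogenolysis finishes.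
- Enabling feature: in the upper unit, O1–C8a–C4a–C4 is a latent 1-oxadiene (an ortho-quinone methide of the phloroglucinol A ring, stabilised by the oxygens at C5 and C7 and by the lower-unit arene on C4). C2 carries a para-oxygenated aryl (ring B) and C3 an acyloxy group, so C2=C3 is a (Z)-β-acyloxystyrene whose polarisation matches the O1–C2 and C3–C4 bonds.
- Stereochemistry: C2 and C3 of the lower unit are bought with (−)-epicatechin; upper C2/C3 cis comes from the Z-alkene, C3/C4 trans from the exo approach, and the absolute sense from a chiral phosphoric acid.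

Key step: step 7

Remark (assumption): the sense of induction of the chiral phosphoric acid in step 7 cannot be predicted with confidence; the (R)-catalyst is written and its mirror image would be used if the opposite face is delivered. Compounds 4, 8 and 10 are taken as commercial.

**Step 1**
Reactants: 1 (−)-epicatechin
Product: 2 5,7,3',4'-tetra-O-benzyl-(−)-epicatechin
Conditions: BnBr (4.4 equiv), K2CO3, DMF, 0 °C to rt
Reagents that add atoms: benzyl bromide, BrCc1ccccc1
Why: Williamson ether synthesis in which carbonate deprotonates only the four phenols, so the secondary 3-OH and both stereocentres stay untouched.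

**Step 2**
Reactants: 2 5,7,3',4'-tetra-O-benzyl-(−)-epicatechin
Product: 3 8-bromo-5,7,3',4'-tetra-O-benzyl-(−)-epicatechin
Conditions: NBS (1.05 equiv), CH2Cl2, −40 °C to rt
Reagents that add atoms: N-bromosuccinimide, O=C1CCC(=O)N1Br
Why: electrophilic aromatic bromination goes to C8, the more reactive position of 5,7-di-O-benzyl flavan-3-ols, and the bromine then blocks C8 so that later substitution is directed to C6.

**Step 3**
Reactants: 3 8-bromo-5,7,3',4'-tetra-O-benzyl-(−)-epicatechin; 4 3,4,5-tris(benzyloxy)benzoic acid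
Product: 5 8-bromo-5,7,3',4'-tetra-O-benzyl-(−)-epicatechin 3-O-[3,4,5-tris(benzyloxy)benzoate]
Conditions: DCC, DMAP, CH2Cl2, rt
Reagents that add atoms: none
Why: Steglich esterification acylates the axial 3-OH with retention, since the C3–O bond is not broken.

**Step 4**
Reactants: 5 8-bromo-5,7,3',4'-tetra-O-benzyl-(−)-epicatechin 3-O-[3,4,5-tris(benzyloxy)benzoate]
Product: 7 6-formyl-8-bromo-5,7,3',4'-tetra-O-benzyl-(−)-epicatechin 3-O-[3,4,5-tris(benzyloxy)benzoate], via aryl iminium chloride 6 (not isolated)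
Conditions: POCl3, DMF, 0 to 60 °C; then ice-water
Reagents that add atoms: N,N-dimethylformamide, CN(C)C=O; water, O
Why: Vilsmeier–Haack formylation should attack C6, the only free position of the trialkoxy-substituted lower A ring, while the ester, the benzyl ethers and the less electron-rich ring B are left alone.

**Step 5**
Reactants: 8 1-(benzyloxy)-4-ethynylbenzene; 4 3,4,5-tris(benzyloxy)benzoic acid
Product: 9 (Z)-2-[4-(benzyloxy)phenyl]ethenyl 3,4,5-tris(benzyloxy)benzoate
Conditions: [RuCl2(p-cymene)]2 (1 mol %), P(4-ClC6H4)3, DMAP (cat.), toluene, 60 °C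
Reagents that add atoms: none
Why: ruthenium-catalysed anti-Markovnikov addition of a carboxylic acid to a terminal alkyne (via a ruthenium vinylidene) should give the Z-enol ester, which fixes the later C2/C3 cis relationship.

**Step 6**
Reactants: 7 6-formyl-8-bromo-5,7,3',4'-tetra-O-benzyl-(−)-epicatechin 3-O-[3,4,5-tris(benzyloxy)benzoate]; 10 3,5-bis(benzyloxy)phenol
Product: 12 [2-hydroxy-4,6-bis(benzyloxy)phenyl](lower-unit C6-yl)methanol (mixture of carbinol epimers), via bromomagnesium phenoxide 11 (not isolated)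
Conditions: 10, EtMgBr (1 equiv), Et2O, 0 °C; solvent change to toluene; 7, rt; then water (pH 7 buffer), 0 °C
Reagents that add atoms: none
Why: ortho-specific hydroxyalkylation of a bromomagnesium phenoxide with an aromatic aldehyde (Casiraghi-type, six-membered magnesium chelate) should form the carbinol C–aryl bond next to the phenol oxygen; the new carbinol centre is not controlled and is planarised in step 7.

**Step 7**
Reactants: 12 [2-hydroxy-4,6-bis(benzyloxy)phenyl](lower-unit C6-yl)methanol; 9 (Z)-2-[4-(benzyloxy)phenyl]ethenyl 3,4,5-tris(benzyloxy)benzoate (3 equiv)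
Product: 14 5,7,4'-tri-O-benzyl-(−)-epiafzelechin 3-O-[3,4,5-tris(benzyloxy)benzoate]-(4β→6)-8-bromo-5,7,3',4'-tetra-O-benzyl-(−)-epicatechin 3-O-[3,4,5-tris(benzyloxy)benzoate], via ortho-quinone methide 13 (not isolated)
Conditions: (R)-TRIP (10 mol %), 5 Å MS, toluene, 0 °C to rt (−H2O)
Reagents that add atoms: none
Why: Proposed new method: the chiral phosphoric acid should ionise the doubly benzylic, donor-stabilised carbinol of 12 with loss of water to the catalyst-bound (E)-ortho-quinone methide 13, whose 1-oxadiene O1=C8a–C4a=C4 then adds to the Z-enol ester 9 in an asynchronous inverse-electron-demand hetero-Diels–Alder reaction, with C3–C4 bond formation running ahead of O1–C2 closure while the charge building at C2 is carried by the para-benzyloxy group of ring B. The closest known reaction type is the Brønsted-acid-catalysed [4+2] cycloaddition of ortho-quinone methides, generated from ortho-hydroxybenzhydrols, with styrenes and enol derivatives to give 2,4-disubstituted chromans; a β-acyloxystyrene as 2π partner and a methide carbon bearing a di-ortho-substituted aryl group go beyond it. The upper pyran ring is closed by an intermolecular [4+2] cycloaddition (O1, C8a, C4a and C4 from 13; C3 and C2 from 9) that makes the O1–C2 and C3–C4 bonds together. C2 and C3 should come out cis because addition across the Z double bond is suprafacial; C3 and C4 (and C2 and C4) should come out trans because the exo approach puts the C3 hydrogen, not the acyloxy or aryl group, next to the orthogonal lower-unit aryl group that sits outside on the E-methide; the absolute sense of the three centres is set by the chiral phosphate, which hydrogen-bonds to the quinone methide oxygen and shields one face, the lower-unit stereocentres being too remote to help. The step needs regioselectivity (C3, not C2, to C4), secured by the para oxygen of ring B, which makes C2 the cation-stabilising terminus while the ester oxygen at C3 is only a weak donor; exo and facial selectivity as described; and chemoselectivity for the cross reaction over self-condensation of 13, for which the quinone methide can form only on the upper A ring (all ortho oxygens of the lower ring are benzylated), 9 is used in excess and the water set free is taken up by the sieves.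

**Step 8**
Reactants: 14 5,7,4'-tri-O-benzyl-(−)-epiafzelechin 3-O-[3,4,5-tris(benzyloxy)benzoate]-(4β→6)-8-bromo-5,7,3',4'-tetra-O-benzyl-(−)-epicatechin 3-O-[3,4,5-tris(benzyloxy)benzoate]
Product: 15 (−)-epiafzelechin 3-O-gallate-(4β→6)-(−)-epicatechin 3-O-gallate (CNP0169607.1)
Conditions: H2 (1 atm), Pd(OH)2/C, Et3N (1.5 equiv), THF/MeOH/H2O, rt
Reagents that add atoms: none
Why: catalytic hydrogenolysis should cleave the thirteen benzyl ethers and the aryl C–Br bond in one operation under near-neutral conditions that leave the esters, the acid-labile interflavan bond and all five stereocentres intact.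

**Compound list**
1 | (−)-epicatechin, (2R,3R) | O[C@@H]1Cc2c(O)cc(O)cc2O[C@@H]1c1ccc(O)c(O)c1 | starting material
2 | 5,7,3',4'-tetra-O-benzyl-(−)-epicatechin | O[C@@H]1Cc2c(OCc3ccccc3)cc(OCc3ccccc3)cc2O[C@@H]1c1ccc(OCc2ccccc2)c(OCc2ccccc2)c1 | intermediate
3 | 8-bromo-5,7,3',4'-tetra-O-benzyl-(−)-epicatechin | O[C@@H]1Cc2c(OCc3ccccc3)cc(OCc3ccccc3)c(Br)c2O[C@@H]1c1ccc(OCc2ccccc2)c(OCc2ccccc2)c1 | intermediate
4 | 3,4,5-tris(benzyloxy)benzoic acid | OC(=O)c1cc(OCc2ccccc2)c(OCc2ccccc2)c(OCc2ccccc2)c1 | starting material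
5 | 8-bromo-5,7,3',4'-tetra-O-benzyl-(−)-epicatechin 3-O-[3,4,5-tris(benzyloxy)benzoate] | O=C(O[C@@H]1Cc2c(OCc3ccccc3)cc(OCc3ccccc3)c(Br)c2O[C@@H]1c1ccc(OCc2ccccc2)c(OCc2ccccc2)c1)c1cc(OCc2ccccc2)c(OCc2ccccc2)c(OCc2ccccc2)c1 | intermediate
6 | C6 N,N-dimethyliminium chloride of 5 (aryl–CH=NMe2+ Cl−) | O=C(O[C@@H]1Cc2c(OCc3ccccc3)c(C=[N+](C)C)c(OCc3ccccc3)c(Br)c2O[C@@H]1c1ccc(OCc2ccccc2)c(OCc2ccccc2)c1)c1cc(OCc2ccccc2)c(OCc2ccccc2)c(OCc2ccccc2)c1.[Cl-] | intermediate
7 | 6-formyl-8-bromo-5,7,3',4'-tetra-O-benzyl-(−)-epicatechin 3-O-[3,4,5-tris(benzyloxy)benzoate] | O=C(O[C@@H]1Cc2c(OCc3ccccc3)c(C=O)c(OCc3ccccc3)c(Br)c2O[C@@H]1c1ccc(OCc2ccccc2)c(OCc2ccccc2)c1)c1cc(OCc2ccccc2)c(OCc2ccccc2)c(OCc2ccccc2)c1 | intermediate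
8 | 1-(benzyloxy)-4-ethynylbenzene | C#Cc1ccc(OCc2ccccc2)cc1 | starting material
9 | (Z)-2-[4-(benzyloxy)phenyl]ethenyl 3,4,5-tris(benzyloxy)benzoate | O=C(O/C=C\c1ccc(OCc2ccccc2)cc1)c1cc(OCc2ccccc2)c(OCc2ccccc2)c(OCc2ccccc2)c1 | intermediate
10 | 3,5-bis(benzyloxy)phenol | Oc1cc(OCc2ccccc2)cc(OCc2ccccc2)c1 | starting material
11 | bromomagnesium 3,5-bis(benzyloxy)phenoxide | Br[Mg]Oc1cc(OCc2ccccc2)cc(OCc2ccccc2)c1 | intermediate
12 | [2-hydroxy-4,6-bis(benzyloxy)phenyl](lower-unit C6-yl)methanol, carbinol epimers, lower unit 2R,3R | O=C(O[C@@H]1Cc2c(OCc3ccccc3)c(C(O)c3c(O)cc(OCc4ccccc4)cc3OCc3ccccc3)c(OCc3ccccc3)c(Br)c2O[C@@H]1c1ccc(OCc2ccccc2)c(OCc2ccccc2)c1)c1cc(OCc2ccccc2)c(OCc2ccccc2)c(OCc2ccccc2)c1 | intermediate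
13 | (E)-ortho-quinone methide: 3,5-bis(benzyloxy)-6-(lower-unit C6-ylmethylidene)cyclohexa-2,4-dien-1-one, aryl anti to the carbonyl | O=C(O[C@@H]1Cc2c(OCc3ccccc3)c(/C=C3/C(=O)C=C(OCc4ccccc4)C=C3OCc3ccccc3)c(OCc3ccccc3)c(Br)c2O[C@@H]1c1ccc(OCc2ccccc2)c(OCc2ccccc2)c1)c1cc(OCc2ccccc2)c(OCc2ccccc2)c(OCc2ccccc2)c1 | intermediate
14 | fully benzylated 8-bromo dimer; upper unit 2R,3R, 2,3-cis, 3,4-trans (4β), lower unit 2R,3R | O=C(O[C@@H]1[C@@H](c2c(OCc4ccccc4)c(Br)c3c(c2OCc2ccccc2)C[C@@H](OC(=O)c2cc(OCc4ccccc4)c(OCc4ccccc4)c(OCc4ccccc4)c2)[C@@H](c2ccc(OCc4ccccc4)c(OCc4ccccc4)c2)O3)c2c(OCc3ccccc3)cc(OCc3ccccc3)cc2O[C@@H]1c1ccc(OCc2ccccc2)cc1)c1cc(OCc2ccccc2)c(OCc2ccccc2)c(OCc2ccccc2)c1 | intermediate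
15 | (−)-epiafzelechin 3-O-gallate-(4β→6)-(−)-epicatechin 3-O-gallate; upper unit 2R,3R,4S, lower unit 2R,3R | O=C(O[C@@H]1[C@@H](c2c(O)cc3c(c2O)C[C@@H](OC(=O)c2cc(O)c(O)c(O)c2)[C@@H](c2ccc(O)c(O)c2)O3)c2c(O)cc(O)cc2O[C@@H]1c1ccc(O)cc1)c1cc(O)c(O)c(O)c1 | target

Total step count: 8. Longest linear sequence: 7 steps (1, 2, 3, 4, 6, 7, 8).

**Steps most likely to fail**

Step 7 (Proposed new method). The hindered, strongly stabilised quinone methide may react too slowly with the enol ester and be lost to self-condensation through the nucleophilic upper A ring. Facial selectivity under the catalyst may be poor. A stepwise ionic pathway may erase the alkene geometry and give the C2 epimer, or the endo approach may give the 3,4-cis isomer. The fallback gives up the cycloaddition and joins two preformed flavan units by the known Lewis-acid coupling of a flavan-4-yl cation with an arene, so the upper heterocycle is then in place before the interflavan bond. It sets out from 5 and from (−)-epiafzelechin F1, bought as the natural product. F1 would be benzylated (BnBr, K2CO3, DMF) to 5,7,4'-tri-O-benzyl-(−)-epiafzelechin F2. Oxidation at C4 with DDQ in the presence of 2-ethoxyethanol (CH2Cl2, rt) would give the 4β-(2-ethoxyethoxy) ether F3, and esterification with 4 (DCC, DMAP) its 3-O-[3,4,5-tris(benzyloxy)benzoate] F4. F4 would be coupled with an excess of 5 (TMSOTf, CH2Cl2, −78 °C). C6 of 5 (C8 being blocked) should attack the cation anti to the 3-acyloxy group, and the route is rejoined at 14.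

Step 6. Carbon–carbon bond formation between two hindered partners may stall, the adduct may ionise in the flask and take up a second phenoxide, or it may lose water during isolation. The fallback replaces the magnesium chelate by a covalent boron template and sets out from 7 and 10. Condensation with phenylboronic acid (cat. propionic acid, toluene, Dean–Stark) should give the 4-(lower-unit C6-yl)-5,7-bis(benzyloxy)-2-phenyl-4H-1,3,2-benzodioxaborin F5. This cyclic boronate is a temporary ring formed ortho-specifically and should be robust to chromatography. Mild transesterification with propane-1,3-diol (THF, rt) should release 12, where the route is rejoined.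

Step 4. Formylation at a position flanked by two benzyloxy groups on a ring deactivated by bromine may be incomplete, and the hydrogen chloride formed may start to remove benzyl groups at the temperature needed. The fallback reverses the polarity at C6 and sets out from 5. Iodination with NIS (cat. TFA, CH2Cl2, 0 °C) should give the 6-iodo-8-bromo ester F6. Iodine–magnesium exchange with i-PrMgCl·LiCl (THF, −40 °C) should be selective for C–I over C–Br and spare the hindered benzoate, giving the C6 arylmagnesium chloride F7. Quenching with DMF and then water should give 7, where the route is rejoined.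

**Further compounds**
F1 | step 7 | (−)-epiafzelechin (purchased) | O[C@@H]1Cc2c(O)cc(O)cc2O[C@@H]1c1ccc(O)cc1
F2 | step 7 | 5,7,4'-tri-O-benzyl-(−)-epiafzelechin | O[C@@H]1Cc2c(OCc3ccccc3)cc(OCc3ccccc3)cc2O[C@@H]1c1ccc(OCc2ccccc2)cc1
F3 | step 7 | 4β-(2-ethoxyethoxy)-5,7,4'-tri-O-benzyl-(−)-epiafzelechin | O[C@@H]1[C@@H](OCCOCC)c2c(OCc3ccccc3)cc(OCc3ccccc3)cc2O[C@@H]1c1ccc(OCc2ccccc2)cc1
F4 | step 7 | 4β-(2-ethoxyethoxy)-5,7,4'-tri-O-benzyl-(−)-epiafzelechin 3-O-[3,4,5-tris(benzyloxy)benzoate] | O=C(O[C@@H]1[C@@H](OCCOCC)c2c(OCc3ccccc3)cc(OCc3ccccc3)cc2O[C@@H]1c1ccc(OCc2ccccc2)cc1)c1cc(OCc2ccccc2)c(OCc2ccccc2)c(OCc2ccccc2)c1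
F5 | step 6 | 4-(lower-unit C6-yl)-5,7-bis(benzyloxy)-2-phenyl-4H-1,3,2-benzodioxaborin | O=C(O[C@@H]1Cc2c(OCc3ccccc3)c(C3OB(c4ccccc4)Oc4cc(OCc5ccccc5)cc(OCc5ccccc5)c34)c(OCc3ccccc3)c(Br)c2O[C@@H]1c1ccc(OCc2ccccc2)c(OCc2ccccc2)c1)c1cc(OCc2ccccc2)c(OCc2ccccc2)c(OCc2ccccc2)c1
F6 | step 4 | 6-iodo-8-bromo-5,7,3',4'-tetra-O-benzyl-(−)-epicatechin 3-O-[3,4,5-tris(benzyloxy)benzoate] | O=C(O[C@@H]1Cc2c(OCc3ccccc3)c(I)c(OCc3ccccc3)c(Br)c2O[C@@H]1c1ccc(OCc2ccccc2)c(OCc2ccccc2)c1)c1cc(OCc2ccccc2)c(OCc2ccccc2)c(OCc2ccccc2)c1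
F7 | step 4 | C6 arylmagnesium chloride of 5 | O=C(O[C@@H]1Cc2c(OCc3ccccc3)c([Mg]Cl)c(OCc3ccccc3)c(Br)c2O[C@@H]1c1ccc(OCc2ccccc2)c(OCc2ccccc2)c1)c1cc(OCc2ccccc2)c(OCc2ccccc2)c(OCc2ccccc2)c1
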